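**Design of a total synthesis of 6-hydroxy-8-(2-hydroxy-4-methoxy-6-pentylphenoxy)-3-pentyl-1H-isochromen-1-one (22)**

Numbering used throughout: ring A is the benzo ring of the isocoumarin (C1 = lactone carbonyl, O2, C3–C8a). Ring B is the aryloxy ring, with C1' on the ether oxygen, C2' OH, C4' OMe and C6' pentyl.

## The problem

Target 22 is a 3-pentylisocoumarin whose ring A carries a free hydroxyl at C6 and, at C8 next to the lactone carbonyl, the ether oxygen that is the only link to ring B. Ring B is a 1,2,4-trioxygenated benzene whose three oxygens are all different (ether oxygen at C1', free hydroxyl at C2', methyl ether at C4'). C6' bears a pentyl chain, so C1' is flanked on both sides and the diaryl ether is hindered from the ring B side. There is no stereocenter, so nothing in the molecule can relay stereocontrol; the task is purely regiochemical. The enol lactone is opened by hydroxide, alkoxides and hard organometallics, and its C3–C4 double bond is reducible, so the late steps cannot use strong base or hydrogenolysis. A free ring B phenol is a hydroquinone monoether and oxidises easily to a quinone. The C4' methyl ether must survive the final unmasking of two phenols. The enabling feature is that C1' carries oxygen, lies para to the methoxy carbon C4', and sits between an oxygenated carbon (C2') and an alkylated carbon (C6'). That is the pattern of a Dötz benzannulation, with CO becoming C1', the carbene carbon C4', the alkenyl carbons C5' and C6', and an alkoxyalkyne C2' and C3'. The phenol emerges free at exactly the oxygen needed for the diaryl ether.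

## Retrosynthesis

**22 to 21.** The two phenols at C6 and C2' are masked as isopropyl ethers in 21. BCl3 removes secondary alkyl aryl ethers and leaves the C4' methyl ether and the diaryl ether alone. Benzyl groups were rejected because hydrogenolysis would endanger the C3–C4 double bond. A single reagent then unmasks both rings in the last step.

**21 to 20, 19, and 18 plus 1.** The lactone O2–C3 bond is cut to give 2-alkynylbenzoic acid 20; a 6-endo-dig closure restores it. Acid 20 comes from aldehyde 19 by oxidation. The C4a–C4 bond of 19 is cut to aryl bromide 18 and hept-1-yne 1 (Sonogashira coupling). Lateral metalation and acylation of a toluate was the neighbouring option. It needs strong base and more steps, whereas the alkyne route brings C3, C4 and the pentyl chain in one piece and needs only catalytic reagents once the diaryl ether exists.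

**18 to 13 plus 17.** The C8–O bond is cut to phenol 13 and fluoroaldehyde 17. Attaching a di-ortho-substituted phenoxide to a finished lactone would rely on a weakly activating, nucleophile-sensitive carbonyl. A formyl group is small, stays coplanar and is the strongest ortho activator available here. Fluoride leaves far faster than bromide in addition–elimination, so the bromine of 17 is kept for the coupling that follows.

**17 to 15 to 14.** The C–CHO bond is cut to aryllithium 16, which is reached by deprotonating 15 at the carbon flanked by fluorine and bromine. Ether 15 is the isopropyl ether of commercial 3-bromo-5-fluorophenol 14. All four substituents of ring A are thus in place after two steps.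

**13 to 7 plus 11 (key disconnection).** Three ring bonds are cut at once: C1'–C2', C1'–C6' and C3'–C4'. Ring B falls apart into alkenyl(methoxy)carbene complex 7 (C4' with its methoxyl, C5', C6' with the pentyl chain), isopropoxyacetylene 11 (C2' with a cleavable ether, C3') and one CO ligand (C1' with the free hydroxyl). No classical aromatic substitution sequence delivers three differentiated oxygens and the alkyl group in one operation. The forward reaction must place the alkoxy carbon of 11 next to the CO-derived carbon.

**7 to 3 plus 4, 3 to 1, and 11 to 9 to 8.** Complex 7 is cut at the carbene carbon to (E)-1-iodohept-1-ene 3 (through alkenyllithium 5) and Cr(CO)6 4. Iodide 3 comes from hept-1-yne 1 by hydrometalation and iodinolysis, so alkyne 1 is the source of both pentyl-bearing units of the target. Ynol ether 11 comes from bromoacetal 9 by double elimination, and 9 from isopropyl vinyl ether 8.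

## Roads not taken

**Alternative 1:** Ring A would be built last on an intact pyranone. The cut is at C4a–C5 and C6–C7. In the forward step the fused 2-pyranone A2 reacts with ketene acetal A3 in a cycloaddition. Loss of CO2 and benzyl alcohol then gives the fully protected isocoumarin A1.
- Merits: the step is metal-free and convergent, and the polarity of A2 and A3 fixes the position of the C6 oxygen. The lactone is never exposed to a nucleophilic aryl ether synthesis. In these respects it is better than the chosen plan.
- Weak points: A2 already contains ring B, so a ring B phenol with three distinct oxygens must still be made, and the route is silent on that. The hindered phenol must also be attached to C4 of an electrophilic bicyclic dione. A2 has two pyranone rings that can both act as dienes or Michael acceptors. A3 is an uncommon reagent that can add without cyclising.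
- Comparison: the chosen plan solves the ring B pattern from three simple components, at the price of stoichiometric chromium and a linear five-step endgame.

**Alternative 2:** Ring A would be made from an aryl ethynyl ether and a vinylketene. Photolysis of diazo ketoester A5 triggers a Wolff shift. The resulting vinylketene adds aryl ynol ether A6 by [2+2] addition, the cyclobutenone opens, and 6-pi closure gives benzoate A4.
- Merits: the hindered diaryl ether oxygen is introduced by alkynylation of a phenol and not by arylation, which avoids the most congested bond formation of the chosen plan. The C6 hydroxyl emerges free and the alkyne for the lactone is already in place. This is a real advantage.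
- Weak points: A5 is a cross-conjugated enynyl diazo ester that needs several steps and is sensitive. Its carbene can add to the neighbouring alkyne instead of rearranging. An aryloxyalkyne is less polarised than the silyloxyalkynes usually used, so the [2+2] regiochemistry and rate are less secure. A6 again presupposes a differentiated ring B phenol, and A4 still needs lactone closure.
- Comparison: the chosen plan has a longer endgame but supplies the phenol this road needs, and each of its steps is of a common type.

**Alternative 3:** Ring B would be formed by a polyketide-type aldol folding. Triketone A8 would cyclise under mild base by attack of its C1 methylene on the C6 ketone, and dehydration would give resorcinol A7.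
- Merits: it is biomimetic and metal-free, needs no protecting group on ring B, and is the shortest road to the ring B carbon skeleton.
- Weak points: the C1 methylene is much less acidic than the two doubly activated methylenes, so the alternative aldol (C7 onto C2) and O-cyclisation to a pyranone compete. A8 would have to be assembled and cyclised with base in the presence of the lactone. A7 has two free hydroxyls, and selective methylation at C4' rests only on a steric difference.
- Comparison: the chosen plan delivers the three oxygens already differentiated. Against that, Alternative 3 avoids chromium and the separate diaryl ether step.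

Key step: step 5

## Route

Remark: ynol ether 11 is volatile and heat-sensitive. It is assumed to be handled as a cold distilled solution and used promptly.

Step 1
Reactants: 1 hept-1-yne
Product: 3 (1E)-1-iodohept-1-ene, via alkenylzirconocene chloride 2 (not isolated)
Conditions: Cp2Zr(H)Cl, THF, rt; then I2, 0 °C
Reagents that add atoms: iodine, SMILES II
Why: Hydrozirconation of a terminal alkyne is a syn addition that places zirconium on the terminal carbon, and iodinolysis of the C–Zr bond proceeds with retention, so only the E iodide should form.

Step 2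
Reactants: 3 (1E)-1-iodohept-1-ene; 4 hexacarbonylchromium
Product: 7 pentacarbonyl[(2E)-1-methoxyoct-2-en-1-ylidene]chromium, via (E)-hept-1-enyllithium 5 (not isolated), via lithium acylchromate 6 (not isolated)
Conditions: t-BuLi (2 equiv), Et2O, −78 °C; add to 4, Et2O, 0 °C → rt; then Me3OBF4, CH2Cl2, 0 °C
Reagents that add atoms: trimethyloxonium tetrafluoroborate, SMILES C[O+](C)C.F[B-](F)(F)F
Why: Iodine–lithium exchange retains the alkene geometry; addition of the alkenyllithium to a CO ligand and O-methylation of the acyl metalate is the Fischer-type synthesis of alkoxycarbene complexes of zerovalent chromium.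

Step 3
Reactants: 8 2-(ethenyloxy)propane (isopropyl vinyl ether)
Product: 9 2-bromo-1,1-bis(propan-2-yloxy)ethane
Conditions: NBS, i-PrOH, −20 → 0 °C
Reagents that add atoms: N-bromosuccinimide, SMILES O=C1CCC(=O)N1Br; propan-2-ol, SMILES CC(C)O
Why: Alkoxybromination of an enol ether: bromination at the terminal carbon gives an oxocarbenium ion that the solvent alcohol traps at the acetal carbon.

Step 4
Reactants: 9 2-bromo-1,1-bis(propan-2-yloxy)ethane
Product: 11 2-(ethynyloxy)propane (isopropoxyacetylene), via sodium isopropoxyethynide 10 (not isolated)
Conditions: NaNH2 (3 equiv), liq. NH3, −35 °C; then aq. NH4Cl, −70 °C; pentane, cold distillation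
Reagents that add atoms: none
Why: Two successive base-induced 1,2-eliminations (of propan-2-ol and of HBr) are the standard synthesis of 1-alkoxyalkynes from haloacetaldehyde acetals; the product is protected as its acetylide until the cold protonation.

Step 5
Reactants: 7 pentacarbonyl[(2E)-1-methoxyoct-2-en-1-ylidene]chromium; 11 2-(ethynyloxy)propane
Product: 13 4-methoxy-2-pentyl-6-(propan-2-yloxy)phenol, via tricarbonylchromium arene complex 12 (not isolated)
Conditions: 11 (2 equiv), THF, 50 °C, Ar; then air, Et2O, rt
Reagents that add atoms: none
Why: Thermal loss of one CO from the zerovalent chromium complex 7 lets alkyne 11 coordinate and insert into the chromium–carbon double bond, forming C3'–C4' and an alkenyl-chelated vinylcarbene. Migratory insertion of a CO ligand then forms C1'–C2' and gives a chromium-bound dienylketene, and ring B closes by 6-pi electrocyclisation of that ketene (C1'–C6'). Tautomerisation of the cyclohexadienone gives the phenol as its Cr(CO)3 complex 12, which mild air oxidation sets free. The closest known reaction type is the Dötz benzannulation of alkenyl(alkoxy)carbene chromium complexes with terminal alkynes; an ynol ether is an uncommon member of that alkyne class. No stereocenter is formed, and the hydrogen on the β-carbon of the E-alkenyl group allows aromatisation. The step needs the isopropoxy carbon to end next to the CO-derived C1'. The steric rule for terminal alkynes secures this (substituted carbon next to the CO carbon), and the polarity of the ynol ether reinforces it, since its nucleophilic CH carbon bonds to the electrophilic carbene carbon. It also needs CO insertion to win over CO-free cyclisation, which the alkenyl carbene, chromium and THF all favour. Decomplexation uses air and no stronger oxidant, so the 4-methoxyphenol is not taken on to a quinone.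

Step 6
Reactants: 14 3-bromo-5-fluorophenol
Product: 15 1-bromo-3-fluoro-5-(propan-2-yloxy)benzene
Conditions: 2-bromopropane, K2CO3, DMF, 60 °C
Reagents that add atoms: 2-bromopropane, SMILES CC(C)Br
Why: Williamson etherification of an acidic halophenol with a secondary bromide in a polar aprotic solvent.

Step 7
Reactants: 15 1-bromo-3-fluoro-5-(propan-2-yloxy)benzene
Product: 17 2-bromo-6-fluoro-4-(propan-2-yloxy)benzaldehyde, via aryllithium 16 (not isolated)
Conditions: LiN(i-Pr)2, THF, −78 °C; DMF, −78 → −20 °C; aq. HCl
Reagents that add atoms: N,N-dimethylformamide, SMILES CN(C)C=O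
Why: Directed ortho-lithiation with an amide base removes the most acidic ring proton, the one flanked by fluorine and bromine, while the bulky isopropoxy group shields its own neighbours; formylation with DMF (Bouveault type) follows, and −78 °C suppresses aryne formation.

Step 8
Reactants: 13 4-methoxy-2-pentyl-6-(propan-2-yloxy)phenol; 17 2-bromo-6-fluoro-4-(propan-2-yloxy)benzaldehyde
Product: 18 2-bromo-6-[4-methoxy-2-pentyl-6-(propan-2-yloxy)phenoxy]-4-(propan-2-yloxy)benzaldehyde
Conditions: K2CO3, DMF (degassed), 90 °C, Ar
Reagents that add atoms: none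
Why: Nucleophilic aromatic substitution (addition–elimination) of fluoride activated by the ortho formyl group; fluoride is displaced far faster than bromide, so the bromine stays for step 9.

Step 9
Reactants: 18 2-bromo-6-[4-methoxy-2-pentyl-6-(propan-2-yloxy)phenoxy]-4-(propan-2-yloxy)benzaldehyde; 1 hept-1-yne
Product: 19 2-(hept-1-yn-1-yl)-6-[4-methoxy-2-pentyl-6-(propan-2-yloxy)phenoxy]-4-(propan-2-yloxy)benzaldehyde
Conditions: PdCl2(PPh3)2 (cat.), CuI (cat.), Et3N, THF, 60 °C, Ar
Reagents that add atoms: none
Why: Sonogashira coupling; the ortho formyl group activates the C–Br bond towards oxidative addition to zerovalent palladium, and nothing else in 18 reacts under these conditions.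

Step 10
Reactants: 19 2-(hept-1-yn-1-yl)-6-[4-methoxy-2-pentyl-6-(propan-2-yloxy)phenoxy]-4-(propan-2-yloxy)benzaldehyde
Product: 20 2-(hept-1-yn-1-yl)-6-[4-methoxy-2-pentyl-6-(propan-2-yloxy)phenoxy]-4-(propan-2-yloxy)benzoic acid
Conditions: NaClO2, NaH2PO4, 2-methylbut-2-ene, t-BuOH/THF/H2O, 0 °C → rt
Reagents that add atoms: sodium chlorite, SMILES [Na+].[O-]Cl=O
Why: Pinnick oxidation converts the aldehyde into the acid under buffered conditions; the alkene scavenger removes hypochlorous acid before it can chlorinate the alkyne or the electron-rich ring B.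

Step 11
Reactants: 20 2-(hept-1-yn-1-yl)-6-[4-methoxy-2-pentyl-6-(propan-2-yloxy)phenoxy]-4-(propan-2-yloxy)benzoic acid
Product: 21 8-[4-methoxy-2-pentyl-6-(propan-2-yloxy)phenoxy]-3-pentyl-6-(propan-2-yloxy)-1H-isochromen-1-one
Conditions: CF3SO3H (10 mol%), ClCH2CH2Cl, 0 °C → rt
Reagents that add atoms: none
Why: Brønsted acid-catalysed cycloisomerisation of a 2-alkynylbenzoic acid: the carboxyl oxygen attacks the distal, pentyl-bearing alkyne carbon in a 6-endo-dig closure and gives the conjugated isocoumarin, whereas base catalysis would favour the 5-exo phthalide.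

Step 12
Reactants: 21 8-[4-methoxy-2-pentyl-6-(propan-2-yloxy)phenoxy]-3-pentyl-6-(propan-2-yloxy)-1H-isochromen-1-one
Product: 22 6-hydroxy-8-(2-hydroxy-4-methoxy-6-pentylphenoxy)-3-pentyl-1H-isochromen-1-one
Conditions: BCl3, CH2Cl2, −78 → 0 °C; then H2O
Reagents that add atoms: none
Why: Lewis acid dealkylation: BCl3 coordinates the ether oxygens and the secondary isopropyl groups leave as 2-chloropropane, while the methyl ether (not next to a chelating carbonyl), the diaryl ether and the lactone should be untouched at this temperature.

## Compound list

1 | hept-1-yne | CCCCCC#C | starting material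
2 | chlorobis(cyclopentadienyl)[(1E)-hept-1-en-1-yl]zirconium | CCCCC/C=C/[Zr+2]Cl.c1cc[cH-]c1.c1cc[cH-]c1 | intermediate
3 | (1E)-1-iodohept-1-ene | CCCCC/C=C/I | intermediate
4 | hexacarbonylchromium | O=C=[Cr](=C=O)(=C=O)(=C=O)(=C=O)=C=O | starting material
5 | [(1E)-hept-1-en-1-yl]lithium | [Li]/C=C/CCCCC | intermediate
6 | lithium pentacarbonyl[(2E)-1-oxidooct-2-en-1-ylidene]chromate | [Li+].CCCCC/C=C/C([O-])=[Cr](=C=O)(=C=O)(=C=O)(=C=O)=C=O | intermediate
7 | pentacarbonyl[(2E)-1-methoxyoct-2-en-1-ylidene]chromium | CCCCC/C=C/C(OC)=[Cr](=C=O)(=C=O)(=C=O)(=C=O)=C=O | intermediate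
8 | 2-(ethenyloxy)propane | C=COC(C)C | starting material
9 | 2-bromo-1,1-bis(propan-2-yloxy)ethane | BrCC(OC(C)C)OC(C)C | intermediate
10 | sodium 2-(propan-2-yloxy)ethyn-1-ide | [Na+].[C-]#COC(C)C | intermediate
11 | 2-(ethynyloxy)propane | C#COC(C)C | intermediate
12 | tricarbonyl[η6-4-methoxy-2-pentyl-6-(propan-2-yloxy)phenol]chromium | CCCCCc1cc(OC)cc(OC(C)C)c1O.O=C=[Cr](=C=O)=C=O | intermediate
13 | 4-methoxy-2-pentyl-6-(propan-2-yloxy)phenol | CCCCCc1cc(OC)cc(OC(C)C)c1O | intermediate
14 | 3-bromo-5-fluorophenol | Oc1cc(F)cc(Br)c1 | starting material
15 | 1-bromo-3-fluoro-5-(propan-2-yloxy)benzene | CC(C)Oc1cc(F)cc(Br)c1 | intermediate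
16 | [2-bromo-6-fluoro-4-(propan-2-yloxy)phenyl]lithium | [Li]c1c(F)cc(OC(C)C)cc1Br | intermediate
17 | 2-bromo-6-fluoro-4-(propan-2-yloxy)benzaldehyde | O=Cc1c(F)cc(OC(C)C)cc1Br | intermediate
18 | 2-bromo-6-[4-methoxy-2-pentyl-6-(propan-2-yloxy)phenoxy]-4-(propan-2-yloxy)benzaldehyde | O=Cc1c(Br)cc(OC(C)C)cc1Oc1c(CCCCC)cc(OC)cc1OC(C)C | intermediate
19 | 2-(hept-1-yn-1-yl)-6-[4-methoxy-2-pentyl-6-(propan-2-yloxy)phenoxy]-4-(propan-2-yloxy)benzaldehyde | O=Cc1c(C#CCCCCC)cc(OC(C)C)cc1Oc1c(CCCCC)cc(OC)cc1OC(C)C | intermediate
20 | 2-(hept-1-yn-1-yl)-6-[4-methoxy-2-pentyl-6-(propan-2-yloxy)phenoxy]-4-(propan-2-yloxy)benzoic acid | OC(=O)c1c(C#CCCCCC)cc(OC(C)C)cc1Oc1c(CCCCC)cc(OC)cc1OC(C)C | intermediate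
21 | 8-[4-methoxy-2-pentyl-6-(propan-2-yloxy)phenoxy]-3-pentyl-6-(propan-2-yloxy)-1H-isochromen-1-one | CCCCCc1cc2cc(OC(C)C)cc(Oc3c(OC(C)C)cc(OC)cc3CCCCC)c2c(=O)o1 | intermediate
22 | 6-hydroxy-8-(2-hydroxy-4-methoxy-6-pentylphenoxy)-3-pentyl-1H-isochromen-1-one | CCCCCc1cc2cc(O)cc(Oc3c(O)cc(OC)cc3CCCCC)c2c(=O)o1 | target

## Step count and risks

Total step count: 12. Longest linear sequence: 8 steps (steps 1, 2, 5, 8, 9, 10, 11, 12).

**Step 5 (key step).**
- What may go wrong: after insertion of the electron-rich alkyne, the new carbene carbon carries an alkoxy group and is stabilised, so CO insertion may be slow and the sequence may stall or divert to CO-free products. Thermal loss of propene from 11 to a ketene and multiple alkyne incorporation are further drains. Over-oxidation of the product during decomplexation is the last.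
- Fallback: this one leaves the chromium chemistry aside. It does not set out from a numbered compound of the route (7 and 11 are set aside) but from commercial 5-pentylbenzene-1,3-diol F1, and it comes back at phenol 13. Vilsmeier–Haack formylation of F1 should give 2,4-dihydroxy-6-pentylbenzaldehyde F2. Methylation with MeI and K2CO3 at the non-chelated hydroxyl para to the formyl group gives 2-hydroxy-4-methoxy-6-pentylbenzaldehyde F3. Alkylation with 2-bromopropane gives 4-methoxy-2-pentyl-6-(propan-2-yloxy)benzaldehyde F4. Baeyer–Villiger oxidation with mCPBA (Dakin type, aryl migration) gives 4-methoxy-2-pentyl-6-(propan-2-yloxy)phenyl formate F5, and methanolysis with K2CO3 gives 13.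

**Step 8.**
- What may go wrong: slow substitution, because the phenoxide is di-ortho-substituted and the para isopropoxy group weakens the activating formyl group. Oxidative degradation of the electron-rich phenoxide at 90 °C is the second concern.
- Fallback: it sets out from aldehyde 17 and comes back at 18. Condensation of 17 with NH2OH·HCl gives 2-bromo-6-fluoro-4-(propan-2-yloxy)benzaldehyde oxime F6, and dehydration with Ac2O gives 2-bromo-6-fluoro-4-(propan-2-yloxy)benzonitrile F7. The linear nitrile is a stronger and sterically smaller activator. Substitution with 13 (K2CO3, DMF) gives 2-bromo-6-[4-methoxy-2-pentyl-6-(propan-2-yloxy)phenoxy]-4-(propan-2-yloxy)benzonitrile F8. Partial reduction with (i-Bu)2AlH at −78 °C and acidic hydrolysis of the aldimine returns 18.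

**Step 11.**
- What may go wrong: competing 5-exo-dig closure to an alkylidenephthalide, or acid-induced loss of an isopropyl group before cyclisation is complete.
- Fallback: it sets out from acid 20 and comes back at 21. Esterification with MeI and K2CO3 gives methyl 2-(hept-1-yn-1-yl)-6-[4-methoxy-2-pentyl-6-(propan-2-yloxy)phenoxy]-4-(propan-2-yloxy)benzoate F9. Iodocyclisation with I2 in CH2Cl2 opens the iodonium ion at the distal carbon with loss of the ester methyl group. It gives 4-iodo-8-[4-methoxy-2-pentyl-6-(propan-2-yloxy)phenoxy]-3-pentyl-6-(propan-2-yloxy)-1H-isochromen-1-one F10. Hydrodeiodination with Pd(OAc)2, PPh3 and HCO2Na then gives 21.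

**Step 7.**
- What may go wrong: partial deprotonation next to the isopropoxy group, giving a regioisomeric aldehyde, or elimination of lithium halide from 16 to an aryne if the temperature rises.
- Fallback: it sets out from phenol 14 and comes back at 17. Para-selective bromination with n-Bu4NBr3 gives 3,4-dibromo-5-fluorophenol F11, and alkylation with 2-bromopropane gives 1,2-dibromo-3-fluoro-5-(propan-2-yloxy)benzene F12. Bromine–magnesium exchange with i-PrMgCl·LiCl at −40 °C takes place at the bromine flanked by fluorine and bromine. It gives [2-bromo-6-fluoro-4-(propan-2-yloxy)phenyl]magnesium chloride F13, which DMF formylates to 17.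

## Further compounds

F1 | step 5 | 5-pentylbenzene-1,3-diol | CCCCCc1cc(O)cc(O)c1
F2 | step 5 | 2,4-dihydroxy-6-pentylbenzaldehyde | O=Cc1c(O)cc(O)cc1CCCCC
F3 | step 5 | 2-hydroxy-4-methoxy-6-pentylbenzaldehyde | O=Cc1c(O)cc(OC)cc1CCCCC
F4 | step 5 | 4-methoxy-2-pentyl-6-(propan-2-yloxy)benzaldehyde | O=Cc1c(OC(C)C)cc(OC)cc1CCCCC
F5 | step 5 | 4-methoxy-2-pentyl-6-(propan-2-yloxy)phenyl formate | O=COc1c(OC(C)C)cc(OC)cc1CCCCC
F6 | step 8 | (E)-2-bromo-6-fluoro-4-(propan-2-yloxy)benzaldehyde oxime | O/N=C/c1c(F)cc(OC(C)C)cc1Br
F7 | step 8 | 2-bromo-6-fluoro-4-(propan-2-yloxy)benzonitrile | N#Cc1c(F)cc(OC(C)C)cc1Br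
F8 | step 8 | 2-bromo-6-[4-methoxy-2-pentyl-6-(propan-2-yloxy)phenoxy]-4-(propan-2-yloxy)benzonitrile | N#Cc1c(Br)cc(OC(C)C)cc1Oc1c(CCCCC)cc(OC)cc1OC(C)C
F9 | step 11 | methyl 2-(hept-1-yn-1-yl)-6-[4-methoxy-2-pentyl-6-(propan-2-yloxy)phenoxy]-4-(propan-2-yloxy)benzoate | COC(=O)c1c(C#CCCCCC)cc(OC(C)C)cc1Oc1c(CCCCC)cc(OC)cc1OC(C)C
F10 | step 11 | 4-iodo-8-[4-methoxy-2-pentyl-6-(propan-2-yloxy)phenoxy]-3-pentyl-6-(propan-2-yloxy)-1H-isochromen-1-one | CCCCCc1oc(=O)c2c(Oc3c(OC(C)C)cc(OC)cc3CCCCC)cc(OC(C)C)cc2c1I
F11 | step 7 | 3,4-dibromo-5-fluorophenol | Oc1cc(F)c(Br)c(Br)c1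
F12 | step 7 | 1,2-dibromo-3-fluoro-5-(propan-2-yloxy)benzene | CC(C)Oc1cc(F)c(Br)c(Br)c1
F13 | step 7 | [2-bromo-6-fluoro-4-(propan-2-yloxy)phenyl]magnesium chloride | Cl[Mg]c1c(F)cc(OC(C)C)cc1Br
A1 | alternative 1 | 6-(benzyloxy)-8-[2-(benzyloxy)-4-methoxy-6-pentylphenoxy]-3-pentyl-1H-isochromen-1-one | CCCCCc1cc2cc(OCc3ccccc3)cc(Oc3c(OCc4ccccc4)cc(OC)cc3CCCCC)c2c(=O)o1
A2 | alternative 1 | 4-[2-(benzyloxy)-4-methoxy-6-pentylphenoxy]-7-pentyl-2H,5H-pyrano[4,3-b]pyran-2,5-dione | O=c1cc(Oc2c(OCc3ccccc3)cc(OC)cc2CCCCC)c2c(=O)oc(CCCCC)cc2o1
A3 | alternative 1 | 1,1-bis(benzyloxy)ethene | C=C(OCc1ccccc1)OCc1ccccc1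
A4 | alternative 2 | methyl 2-[2-(benzyloxy)-4-methoxy-6-pentylphenoxy]-6-(hept-1-yn-1-yl)-4-hydroxybenzoate | COC(=O)c1c(Oc2c(OCc3ccccc3)cc(OC)cc2CCCCC)cc(O)cc1C#CCCCCC
A5 | alternative 2 | methyl 2-diazo-4-methylidene-3-oxoundec-5-ynoate | COC(=O)C(=[N+]=[N-])C(=O)C(=C)C#CCCCCC
A6 | alternative 2 | 1-(benzyloxy)-2-(ethynyloxy)-5-methoxy-3-pentylbenzene | C#COc1c(OCc2ccccc2)cc(OC)cc1CCCCC
A7 | alternative 3 | 6-(benzyloxy)-8-(2,4-dihydroxy-6-pentylphenoxy)-3-pentyl-1H-isochromen-1-one | CCCCCc1cc2cc(OCc3ccccc3)cc(Oc3c(O)cc(O)cc3CCCCC)c2c(=O)o1
A8 | alternative 3 | 1-{[6-(benzyloxy)-1-oxo-3-pentyl-1H-isochromen-8-yl]oxy}undecane-2,4,6-trione | CCCCCC(=O)CC(=O)CC(=O)COc1cc(OCc2ccccc2)cc2cc(CCCCC)oc(=O)c12
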